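Everything rests on deleting the lactone oxygen O1 of coumarin ring A. Without it, C2 is bonded directly to C8a and the pyranone becomes the five-membered ring of a syringyl-derived indan-1-one. The feature exploited is that C8a has methoxy groups ortho (C8) and para (C6) to it. This aryl carbon should therefore migrate in a Baeyer–Villiger oxidation, which delivers the fourth arene oxygen and the six-membered lactone in one operation. The precursor is racemic 6-benzyloxy-5,7-dimethoxyindan-1-one carrying the 7-oxygen of isofraxidin on its sp3 α-carbon (future C3), so the C3–O bond comes from a simple SN2 reaction. Dehydrogenation across C3–C4 and debenzylation complete the achiral target.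

Key step: step 6

Remark on stereochemistry: the target SMILES holds no stereocentre, no stereogenic double bond and no configurationally stable axis, so it is achiral and there is no enantiomer to select. Compounds 7, 9 and 11 are carried as racemates and 10 as a mixture of diastereomers. Their single sp3 centre disappears in step 7.

Step 1
Reactants: 1 sinapic acid
Product: 2 3-(4-hydroxy-3,5-dimethoxyphenyl)propanoic acid (dihydrosinapic acid)
Conditions: H2 (1 atm), 10% Pd/C, MeOH, rt
Reagents that add atoms: none
Why: Catalytic hydrogenation of a cinnamic acid C=C over Pd/C is fast at ambient pressure and leaves the arene, the phenol, the methyl ethers and the acid untouched; no stereocentre forms.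

Step 2
Reactants: 2 dihydrosinapic acid
Product: 3 6-hydroxy-5,7-dimethoxyindan-1-one
Conditions: Eaton's reagent (P2O5/MeSO3H), rt to 40 °C
Reagents that add atoms: none
Why: In this intramolecular Friedel–Crafts acylation the two free ring positions are equivalent by symmetry and each lies ortho to one methoxy and para to the other, so only one indanone can form, while the hindered phenol flanked by two methoxy groups stays free in the strongly acidic medium.

Step 3
Reactants: 3 6-hydroxy-5,7-dimethoxyindan-1-one; 4 benzyl bromide
Product: 5 6-benzyloxy-5,7-dimethoxyindan-1-one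
Conditions: K2CO3, DMF, 50 °C
Reagents that add atoms: none
Why: This is a Williamson etherification of the only acidic OH (carbonate is too weak to C-alkylate the ketone), and benzyl is chosen because it withstands base and peracid, sits meta to the carbon that migrates in step 6, and sits para to C4a, where it assists step 7.

Step 4
Reactants: 5 6-benzyloxy-5,7-dimethoxyindan-1-one
Product: 7 (±)-6-benzyloxy-2-bromo-5,7-dimethoxyindan-1-one, via trimethylsilyl enol ether 6 (not isolated)
Conditions: TMSOTf, Et3N, CH2Cl2, 0 °C; then NBS, 0 °C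
Reagents that add atoms: N-bromosuccinimide O=C1CCC(=O)N1Br; trimethylsilyl triflate C[Si](C)(C)OS(=O)(=O)C(F)(F)F (its Me3Si group is found in 6 only)
Why: Soft enolisation followed by electrophilic bromination of the silyl enol ether places bromine on C2, which is far more nucleophilic than the activated aromatic C4–H, so the nuclear bromination and dibromination that free bromine would risk are avoided; the new C2 centre is racemic.

Step 5
Reactants: 7 (±)-6-benzyloxy-2-bromo-5,7-dimethoxyindan-1-one; 8 isofraxidin
Product: 9 (±)-6-benzyloxy-2-[(6,8-dimethoxy-2-oxo-2H-chromen-7-yl)oxy]-5,7-dimethoxyindan-1-one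
Conditions: K2CO3, DMF, 0 °C to rt, N2
Reagents that add atoms: none
Why: This is an SN2 (Williamson-type) displacement at a carbonyl-activated secondary bromide, as is known for 2-bromoindan-1-ones and phenols, and the acceptor-conjugated 7-phenoxide is a weak base with both ortho positions blocked, so O-alkylation should outrun loss of HBr; the centre stays racemic.

Step 6
Reactants: 9 (±)-6-benzyloxy-2-[(6,8-dimethoxy-2-oxo-2H-chromen-7-yl)oxy]-5,7-dimethoxyindan-1-one
Product: 11 (±)-7-benzyloxy-3-[(6,8-dimethoxy-2-oxo-2H-chromen-7-yl)oxy]-6,8-dimethoxy-3,4-dihydrocoumarin, via Criegee adduct 10 (not isolated)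
Conditions: mCPBA, TFA (1 equiv), CH2Cl2, 0 °C to rt, dark
Reagents that add atoms: mCPBA (3-chloroperoxybenzoic acid) OOC(=O)c1cccc(Cl)c1
Why: Acid-assisted addition of the peracid to the C1 ketone gives Criegee adduct 10, in which the aryl carbon C7a shifts with its bonding pair to the proximal peroxide oxygen while 3-chlorobenzoate departs, so that O1–C8a and O1–C2 are made and C2–C8a is broken (coumarin numbering). The closest known reaction types are the Baeyer–Villiger oxidation of 1-indanones to 3,4-dihydrocoumarins and that of electron-rich aryl α-aryloxyalkyl ketones to aryl esters. The six-membered lactone arises by one-atom ring expansion of the five-membered ketone through this 1,2-shift, that is by insertion, so no exo or endo cyclisation mode is involved. No stereocentre is created; the racemic aryloxy-bearing carbon is a spectator that becomes C3 and is flattened in step 7. The step needs migration of C7a rather than of the oxygen-bearing C2, which the methoxy groups ortho (C7) and para (C5) to C7a should secure by stabilising the developing positive charge, whereas the oxygen on C2 is inductively withdrawing and is tied to an acceptor-substituted coumarin ring. The cinnamate-like C3'=C4' bond of unit B is too electron-poor for mCPBA, and using mCPBA instead of a stronger peracid limits further oxidation of the tetraoxygenated ring.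

Step 7
Reactants: 11 (±)-7-benzyloxy-3-[(6,8-dimethoxy-2-oxo-2H-chromen-7-yl)oxy]-6,8-dimethoxy-3,4-dihydrocoumarin
Product: 12 7-benzyloxy-3-[(6,8-dimethoxy-2-oxo-2H-chromen-7-yl)oxy]-6,8-dimethoxycoumarin
Conditions: DDQ, 1,4-dioxane, reflux
Reagents that add atoms: none
Why: In this DDQ dehydrogenation, the standard conversion of 3,4-dihydrocoumarins into coumarins, hydride is taken from benzylic C4, whose cation is stabilised by the para 7-benzyloxy group, and loss of the acidic C3–H then gives the conjugated lactone and erases the only stereocentre.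

Step 8
Reactants: 12 7-benzyloxy-3-[(6,8-dimethoxy-2-oxo-2H-chromen-7-yl)oxy]-6,8-dimethoxycoumarin
Product: 13 7-hydroxy-3-[(6,8-dimethoxy-2-oxo-2H-chromen-7-yl)oxy]-6,8-dimethoxycoumarin (target)
Conditions: BCl3, pentamethylbenzene, CH2Cl2, −78 °C; then MeOH, H2O
Reagents that add atoms: none
Why: In this Lewis-acid debenzylation with a cation scavenger, BCl3 ionises the aryl benzyl ether at −78 °C and pentamethylbenzene traps the benzyl cation by Friedel–Crafts alkylation, while the four methyl ethers (none chelated to a carbonyl), the C3–O–aryl ether and both lactone C=C bonds, which hydrogenolysis could saturate, are left alone.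

Compound list
1 | sinapic acid, (E)-3-(4-hydroxy-3,5-dimethoxyphenyl)prop-2-enoic acid | COc1cc(/C=C/C(O)=O)cc(OC)c1O | starting material
2 | 3-(4-hydroxy-3,5-dimethoxyphenyl)propanoic acid | COc1cc(CCC(O)=O)cc(OC)c1O | intermediate
3 | 6-hydroxy-5,7-dimethoxyindan-1-one | O=C1CCc2cc(OC)c(O)c(OC)c12 | intermediate
4 | benzyl bromide | BrCc1ccccc1 | starting material
5 | 6-benzyloxy-5,7-dimethoxyindan-1-one | O=C1CCc2cc(OC)c(OCc3ccccc3)c(OC)c12 | intermediate
6 | trimethylsilyl enol ether of 5 (C1–OSiMe3, C1=C2, indanone numbering; formed in situ) | C[Si](C)(C)OC1=CCc2cc(OC)c(OCc3ccccc3)c(OC)c12 | intermediate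
7 | (±)-6-benzyloxy-2-bromo-5,7-dimethoxyindan-1-one | O=C1C(Br)Cc2cc(OC)c(OCc3ccccc3)c(OC)c12 | intermediate
8 | isofraxidin, 7-hydroxy-6,8-dimethoxycoumarin | COc1cc2ccc(=O)oc2c(OC)c1O | starting material
9 | (±)-6-benzyloxy-2-[(6,8-dimethoxy-2-oxo-2H-chromen-7-yl)oxy]-5,7-dimethoxyindan-1-one | O=C1C(Oc2c(OC)cc3ccc(=O)oc3c2OC)Cc2cc(OC)c(OCc3ccccc3)c(OC)c12 | intermediate
10 | Criegee adduct of 9 with mCPBA (C1 carries OH and OOC(O)Ar; diastereomer mixture, formed in situ) | OC1(OOC(=O)c2cccc(Cl)c2)C(Oc2c(OC)cc3ccc(=O)oc3c2OC)Cc2cc(OC)c(OCc3ccccc3)c(OC)c12 | intermediate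
11 | (±)-7-benzyloxy-3-[(6,8-dimethoxy-2-oxo-2H-chromen-7-yl)oxy]-6,8-dimethoxy-3,4-dihydrocoumarin | O=C1Oc2c(OC)c(OCc3ccccc3)c(OC)cc2CC1Oc1c(OC)cc2ccc(=O)oc2c1OC | intermediate
12 | 7-benzyloxy-3-[(6,8-dimethoxy-2-oxo-2H-chromen-7-yl)oxy]-6,8-dimethoxycoumarin | COc1cc2cc(Oc3c(OC)cc4ccc(=O)oc4c3OC)c(=O)oc2c(OC)c1OCc1ccccc1 | intermediate
13 | 7-hydroxy-3-[(6,8-dimethoxy-2-oxo-2H-chromen-7-yl)oxy]-6,8-dimethoxycoumarin (achiral) | COc1cc2cc(Oc3c(OC)cc4ccc(=O)oc4c3OC)c(=O)oc2c(OC)c1O | target

Total step count: 8. Longest linear sequence: 8 steps (1 to 13); 4 and 8 are purchased and enter in steps 3 and 5.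

Steps most likely to fail

Step 6. What may go wrong:
- The oxygen-bearing sp3 carbon C2 shifts instead of the aryl carbon.
- The peracid attacks the enol form, giving α-hydroxylation followed by loss of the aryloxy group.
- The electron-rich ring is oxidised further.

The fallback sets out from 8 and comes back at 12. It gives up the oxygen insertion and builds the pyranone of ring A by a Perkin-type condensation. Isofraxidin 8 is benzylated with 4 (K2CO3, DMF) to 7-O-benzylisofraxidin F1. Its C3=C4 bond is cleaved by ozonolysis (O3, CH2Cl2, −78 °C; Me2S; aq. NaHCO3) to 4-benzyloxy-2-hydroxy-3,5-dimethoxybenzaldehyde F2. A second portion of 8 is alkylated with tert-butyl bromoacetate (K2CO3, acetone) to tert-butyl (isofraxidin-7-yloxy)acetate F3. TFA in CH2Cl2 unmasks this to (isofraxidin-7-yloxy)acetic acid F4. Heating F2 with F4 in Ac2O/Et3N, the Perkin–Oglialoro synthesis of 3-aryloxycoumarins, should give 12 directly, after which only step 8 remains.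

Step 5. What may go wrong:
- Bromide 7 is dehydrobrominated to an indenone that polymerises.
- The doubly ortho-substituted, weakly nucleophilic phenoxide attacks slowly.
- The enolisable product is oxidised by air under base.

The fallback sets out from 5 and comes back at 9. It forms the C2–O bond without base and without a leaving group. Claisen formylation of 5 (HCO2Et, NaH, THF) should give 6-benzyloxy-2-formyl-5,7-dimethoxyindan-1-one F5. Deformylative Regitz diazo transfer (TsN3, Et3N, CH2Cl2) converts it into 6-benzyloxy-2-diazo-5,7-dimethoxyindan-1-one F6. Slow addition of F6 to 8 and catalytic Rh2(OAc)4 in 1,2-dichloroethane should deliver 9 by O–H insertion of the rhodium carbenoid.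

Step 7. What may go wrong:
- Hydride abstraction from C4 is sluggish, so the reaction needs prolonged heating.
- Under that heating the benzyl group is lost oxidatively, or the benzylic cation is captured by the hydroquinone.

The fallback sets out from 11 and comes back at 13. It reverses the order of the endgame and changes the oxidation mechanism. BCl3 and pentamethylbenzene (CH2Cl2, −78 °C) first free the phenol to give the 3,4-dihydro target F7. Ag2O in CH2Cl2 at rt then oxidises this syringyl-type phenol to the p-quinone methide F8 (C7=O, C4a=C4). Its acidic C3–H is lost on addition of catalytic Et3N, which re-aromatises ring A and gives 13.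

Further compounds
F1 | step 6 | 7-O-benzylisofraxidin (7-benzyloxy-6,8-dimethoxycoumarin) | COc1cc2ccc(=O)oc2c(OC)c1OCc1ccccc1
F2 | step 6 | 4-benzyloxy-2-hydroxy-3,5-dimethoxybenzaldehyde | O=Cc1cc(OC)c(OCc2ccccc2)c(OC)c1O
F3 | step 6 | tert-butyl 2-[(6,8-dimethoxy-2-oxo-2H-chromen-7-yl)oxy]acetate | COc1cc2ccc(=O)oc2c(OC)c1OCC(=O)OC(C)(C)C
F4 | step 6 | 2-[(6,8-dimethoxy-2-oxo-2H-chromen-7-yl)oxy]acetic acid | COc1cc2ccc(=O)oc2c(OC)c1OCC(=O)O
F5 | step 5 | 6-benzyloxy-2-formyl-5,7-dimethoxyindan-1-one (drawn as the formyl tautomer of the hydroxymethylene ketone, racemic and labile) | O=CC1Cc2cc(OC)c(OCc3ccccc3)c(OC)c2C1=O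
F6 | step 5 | 6-benzyloxy-2-diazo-5,7-dimethoxyindan-1-one | [N-]=[N+]=C1Cc2cc(OC)c(OCc3ccccc3)c(OC)c2C1=O
F7 | step 7 | (±)-7-hydroxy-3-[(6,8-dimethoxy-2-oxo-2H-chromen-7-yl)oxy]-6,8-dimethoxy-3,4-dihydrocoumarin | O=C1Oc2c(OC)c(O)c(OC)cc2CC1Oc1c(OC)cc2ccc(=O)oc2c1OC
F8 | step 7 | (±)-p-quinone methide of F7 (C7=O, C4a=C4, C3 still sp3) | O=C1OC2=C(OC)C(=O)C(OC)=CC2=CC1Oc1c(OC)cc2ccc(=O)oc2c1OC
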